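**Retrosynthetic overview**
1. Feature used: the ether oxygen is flanked on ring A (C1 CO2H, C2 OMe, C3 carbinol chain, C6 O) by the carboxyl-bearing C1 and on ring B (C1' O, C2' OH, C3' H, C4' CH3, C5' H, C6' CHO) by the formyl-bearing C6'. These two carbons can therefore be joined as ArCO2–CH2Ar in an eight-membered dibenzo lactone, and C1'–C4' with O, O and CH3 is the C3–C6 diene of a 3-aryloxy-4-alkoxy-6-methyl-2-pyrone.
2. Target ⇒ that lactone: removal of silyl and MOM groups, ArCH2OH → ArCHO, hydroxide opening of the lactone.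
3. Lactone ⇒ propargyl benzoate of ring A carrying the pyron-3-yl ether: bonds C1'–C6' and C4'–C5' come from an intramolecular pyrone/alkyne Diels–Alder reaction followed by loss of CO2.
4. Pyronyl ether ⇒ ring A salicylate-type phenol + 3-diazo derivative of triacetic acid lactone (O–H insertion). Ring A ⇒ 4-hydroxy-2-methoxybenzaldehyde (isobutyl Grignard, oxidation, CBS reduction to S, metalation/carboxylation between the two oxygens).
5. Ring order: ring A and the pyrone ring are bought; ring B and the eight-membered lactone close together in the key step; the lactone ring is opened again afterwards.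

Key step: step 13

Assumption: the carbinol carbon of the given SMILES is read as S (O > aryl C > CH2 > H). In every SMILES below it is written in the same atom order as in the target.

**Step 1**
Reactants: 1 4-hydroxy-2-methoxybenzaldehyde
Product: 2 2-methoxy-4-(methoxymethoxy)benzaldehyde
Conditions: MOMCl, iPr2NEt, CH2Cl2, 0 °C → rt
Reagents that add atoms: chloromethyl methyl ether (MOMCl), COCCl
Why: Williamson-type O-alkylation of the acidic phenol should be clean, and the MOM acetal is chosen because it survives steps 2–5 and later helps to direct the metalation.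

**Step 2**
Reactants: 2 2-methoxy-4-(methoxymethoxy)benzaldehyde; 3 isobutylmagnesium bromide
Product: 4 rac-1-[2-methoxy-4-(methoxymethoxy)phenyl]-3-methylbutan-1-ol
Conditions: iBuMgBr, THF, −20 → 0 °C; aq. NH4Cl
Reagents that add atoms: isobutylmagnesium bromide (3), CC(C)C[Mg]Br
Why: Grignard 1,2-addition to the aldehyde should install the isobutyl chain, and the alcohol is taken on as the racemate because its configuration is erased in step 3 and set in step 4.

**Step 3**
Reactants: 4 rac-1-[2-methoxy-4-(methoxymethoxy)phenyl]-3-methylbutan-1-ol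
Product: 5 1-[2-methoxy-4-(methoxymethoxy)phenyl]-3-methylbutan-1-one
Conditions: activated MnO2, CH2Cl2, rt
Reagents that add atoms: none
Why: MnO2 oxidation of an electron-rich benzylic alcohol to the aryl ketone is a neutral reaction that should leave the acetal and the methyl ether untouched.

**Step 4**
Reactants: 5 1-[2-methoxy-4-(methoxymethoxy)phenyl]-3-methylbutan-1-one
Product: 6 (1S)-1-[2-methoxy-4-(methoxymethoxy)phenyl]-3-methylbutan-1-ol
Conditions: (R)-2-methyl-CBS-oxazaborolidine (10 mol %), BH3·SMe2, THF, −20 °C; MeOH, aqueous work-up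
Reagents that add atoms: none
Why: In the Corey–Bakshi–Shibata reduction the (R)-oxazaborolidine should bind the ketone with the aryl group as the large and the CH2 of isobutyl as the small substituent and deliver hydride to the Re face, which sets the S configuration.

**Step 5**
Reactants: 6 (1S)-1-[2-methoxy-4-(methoxymethoxy)phenyl]-3-methylbutan-1-ol
Product: 7 tert-butyl{(1S)-1-[2-methoxy-4-(methoxymethoxy)phenyl]-3-methylbutoxy}dimethylsilane
Conditions: TBSCl, imidazole, DMF, rt → 40 °C
Reagents that add atoms: tert-butyldimethylsilyl chloride (TBSCl), CC(C)(C)[Si](C)(C)Cl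
Why: Imidazole-promoted silylation takes place at oxygen only, so the S centre is kept, and the silyl ether tolerates organolithium, carbenoid, heat and hydroxide in the later steps.

**Step 6**
Reactants: 7 tert-butyl{(1S)-1-[2-methoxy-4-(methoxymethoxy)phenyl]-3-methylbutoxy}dimethylsilane
Product: 9 benzyl 3-[(1S)-1-(tert-butyldimethylsilyloxy)-3-methylbutyl]-2-methoxy-6-(methoxymethoxy)benzoate, via aryllithium 8 (not isolated)
Conditions: n-BuLi, TMEDA, THF, −78 → 0 °C; then ClCO2Bn, −78 °C → rt
Reagents that add atoms: n-butyllithium, [Li]CCCC (lithium of 8); benzyl chloroformate, O=C(Cl)OCc1ccccc1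
Why: In this directed ortho-metalation the ring C–H flanked by OMe and OMOM is the most acidic and both oxygens can hold lithium, acylation by the chloroformate should give the ester in the same flask, and crowding around the new ester blocks a second addition.

**Step 7**
Reactants: 9 benzyl 3-[(1S)-1-(tert-butyldimethylsilyloxy)-3-methylbutyl]-2-methoxy-6-(methoxymethoxy)benzoate
Product: 11 benzyl 3-[(1S)-1-(tert-butyldimethylsilyloxy)-3-methylbutyl]-6-hydroxy-2-methoxybenzoate, via aryl trimethylsilyl ether 10 (not isolated)
Conditions: TMSOTf, 2,2'-bipyridyl, MeCN, 0 °C → rt; then H2O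
Reagents that add atoms: trimethylsilyl triflate, C[Si](C)(C)OS(=O)(=O)C(F)(F)F (silyl group of 10, lost again with water)
Why: The silyl triflate/2,2'-bipyridyl cleavage of aromatic MOM ethers runs without free acid through the aryl silyl ether, so it should spare the TBS ether and avoid ionisation of the benzylic C–O bond para to the freed phenol, which keeps the S centre.

**Step 8**
Reactants: 12 triacetic acid lactone (4-hydroxy-6-methyl-2H-pyran-2-one)
Product: 13 3-diazo-6-methyl-2H-pyran-2,4(3H)-dione
Conditions: 4-acetamidobenzenesulfonyl azide, Et3N, MeCN, 0 °C → rt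
Reagents that add atoms: 4-acetamidobenzenesulfonyl azide, CC(=O)Nc1ccc(cc1)S(=O)(=O)N=[N+]=[N-]
Why: Regitz diazo transfer to the doubly activated C3 of a cyclic 1,3-dicarbonyl compound is a standard reaction and needs only a mild amine base.

**Step 9**
Reactants: 11 benzyl 3-[(1S)-1-(tert-butyldimethylsilyloxy)-3-methylbutyl]-6-hydroxy-2-methoxybenzoate; 13 3-diazo-6-methyl-2H-pyran-2,4(3H)-dione
Product: 14 benzyl 3-[(1S)-1-(tert-butyldimethylsilyloxy)-3-methylbutyl]-6-[(4-hydroxy-6-methyl-2-oxo-2H-pyran-3-yl)oxy]-2-methoxybenzoate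
Conditions: Rh2(OAc)4 (2 mol %), PhF, 80 °C, slow addition of 13
Reagents that add atoms: 3-diazo-6-methyl-2H-pyran-2,4(3H)-dione (13), CC1=CC(=O)C(=[N+]=[N-])C(=O)O1
Why: In this rhodium carbenoid O–H insertion, loss of N2 gives an electrophilic carbenoid at C3, the phenol oxygen adds, and proton shift with enolisation should give the 3-aryloxy-4-hydroxy-2-pyrone under neutral conditions; the carboxyl is held as a benzyl ester here because a terminal alkyne would compete for the carbenoid.

**Step 10**
Reactants: 14 benzyl 3-[(1S)-1-(tert-butyldimethylsilyloxy)-3-methylbutyl]-6-[(4-hydroxy-6-methyl-2-oxo-2H-pyran-3-yl)oxy]-2-methoxybenzoate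
Product: 15 benzyl 3-[(1S)-1-(tert-butyldimethylsilyloxy)-3-methylbutyl]-2-methoxy-6-{[4-(methoxymethoxy)-6-methyl-2-oxo-2H-pyran-3-yl]oxy}benzoate
Conditions: MOMCl, iPr2NEt, CH2Cl2, 0 °C
Reagents that add atoms: chloromethyl methyl ether (MOMCl), COCCl
Why: O-alkylation of the vinylogous acid with a hard electrophile and an amine base should occur at the C4 oxygen and keep the 2-pyrone form, and MOM has no β-hydrogen, so it cannot be lost by thermal elimination in step 13.

**Step 11**
Reactants: 15 benzyl 3-[(1S)-1-(tert-butyldimethylsilyloxy)-3-methylbutyl]-2-methoxy-6-{[4-(methoxymethoxy)-6-methyl-2-oxo-2H-pyran-3-yl]oxy}benzoate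
Product: 16 3-[(1S)-1-(tert-butyldimethylsilyloxy)-3-methylbutyl]-2-methoxy-6-{[4-(methoxymethoxy)-6-methyl-2-oxo-2H-pyran-3-yl]oxy}benzoic acid
Conditions: H2 (1 atm), Pd/C (10 wt %), EtOAc, rt; used crude
Reagents that add atoms: none
Why: Hydrogenolysis of a benzyl ester at one atmosphere is much faster than saturation of a 4-alkoxy-2-pyrone, cleaves the O–CH2Ph bond away from the crowded carboxyl, and leaves acetal, silyl ether and the S centre alone.

**Step 12**
Reactants: 16 3-[(1S)-1-(tert-butyldimethylsilyloxy)-3-methylbutyl]-2-methoxy-6-{[4-(methoxymethoxy)-6-methyl-2-oxo-2H-pyran-3-yl]oxy}benzoic acid; 17 propargyl bromide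
Product: 18 prop-2-yn-1-yl 3-[(1S)-1-(tert-butyldimethylsilyloxy)-3-methylbutyl]-2-methoxy-6-{[4-(methoxymethoxy)-6-methyl-2-oxo-2H-pyran-3-yl]oxy}benzoate
Conditions: propargyl bromide, K2CO3, DMF, 0 °C → rt
Reagents that add atoms: propargyl bromide (17), C#CCBr
Why: SN2 alkylation of the carboxylate forms the ester at the propargylic carbon, so it does not depend on access to the doubly ortho-substituted carbonyl carbon, and the mild base should leave the pyrone intact.

**Step 13**
Reactants: 18 prop-2-yn-1-yl 3-[(1S)-1-(tert-butyldimethylsilyloxy)-3-methylbutyl]-2-methoxy-6-{[4-(methoxymethoxy)-6-methyl-2-oxo-2H-pyran-3-yl]oxy}benzoate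
Product: 20 3-[(1S)-1-(tert-butyldimethylsilyloxy)-3-methylbutyl]-4-methoxy-11-(methoxymethoxy)-9-methyl-5H,7H-dibenzo[b,g][1,5]dioxocin-5-one, via bridged bicyclic lactone 19 (not isolated)
Conditions: o-dichlorobenzene (0.005 M, degassed), BHT, sealed vessel, 200–210 °C
Reagents that add atoms: none
Why: Proposed new method: the alkyne of 18 should add suprafacially to pyrone C3 and C6 in a concerted [4+2] cycloaddition to give the 2-oxabicyclo[2.2.2]octadienone 19, which should at once expel CO2 in a retro-[4+2] step, so that aromatisation makes the sequence irreversible. The closest known reaction type is the thermal intramolecular 2-pyrone/alkyne Diels–Alder reaction with decarboxylation, established for short tethers that close five- and six-membered rings, whereas a six-atom aryl ether/benzoate tether has not been tested. Ring B closes by the cycloaddition itself (four pyrone carbons plus two alkyne carbons, new bonds C1'–C6' and C4'–C5'), and the eight-membered lactone closes in the same event in the fused mode through the C1'–C6' bond, its other six atoms (ether O, C6 and C1 of ring A, carboxyl C, ester O, CH2) being the tether. The two ortho substituents turn the benzoate out of the plane of ring A and hold the pyrone face beside it, which should offset in part the cost of the less stable E ester rotamer and the poor electronic match of an electron-rich pyrone with an unactivated alkyne, hence the high temperature and the heat-stable MOM and TBS groups. The selectivity required is regiochemical (internal alkyne carbon to pyrone C3), and the tether secures it because the reverse orientation would demand a strained meta-bridged arene. No stereocentre is created in 20, since the bridgeheads of 19 become aromatic carbons, and the S carbinol carbon takes no part.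

**Step 14**
Reactants: 20 3-[(1S)-1-(tert-butyldimethylsilyloxy)-3-methylbutyl]-4-methoxy-11-(methoxymethoxy)-9-methyl-5H,7H-dibenzo[b,g][1,5]dioxocin-5-one
Product: 21 3-[(1S)-1-(tert-butyldimethylsilyloxy)-3-methylbutyl]-6-[2-(hydroxymethyl)-6-(methoxymethoxy)-4-methylphenoxy]-2-methoxybenzoic acid
Conditions: LiOH, THF/H2O (3:1), 45 °C; then 1 M HCl to pH 4, 0 °C
Reagents that add atoms: lithium hydroxide, [Li+].[OH-]
Why: Saponification should be easier than for an open 2,6-disubstituted benzoate because the medium-ring lactone is strained and held in the reactive E geometry, methanol is left out so that no methyl ester can form, and MOM and TBS are stable to base.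

**Step 15**
Reactants: 21 3-[(1S)-1-(tert-butyldimethylsilyloxy)-3-methylbutyl]-6-[2-(hydroxymethyl)-6-(methoxymethoxy)-4-methylphenoxy]-2-methoxybenzoic acid
Product: 22 3-[(1S)-1-(tert-butyldimethylsilyloxy)-3-methylbutyl]-6-[2-formyl-6-(methoxymethoxy)-4-methylphenoxy]-2-methoxybenzoic acid
Conditions: TEMPO (10 mol %), PhI(OAc)2, CH2Cl2, rt
Reagents that add atoms: none
Why: The oxoammonium (TEMPO/PhI(OAc)2) oxidation stops at the aldehyde in the absence of water and tolerates a free acid, and the primary benzylic alcohol is the only free hydroxyl because carbinol and phenol are still masked.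

**Step 16**
Reactants: 22 3-[(1S)-1-(tert-butyldimethylsilyloxy)-3-methylbutyl]-6-[2-formyl-6-(methoxymethoxy)-4-methylphenoxy]-2-methoxybenzoic acid
Product: 24 3-[(1S)-1-(tert-butyldimethylsilyloxy)-3-methylbutyl]-6-(2-formyl-6-hydroxy-4-methylphenoxy)-2-methoxybenzoic acid, via bis(trimethylsilyl) derivative 23 (not isolated)
Conditions: TMSOTf (4 equiv), 2,2'-bipyridyl (6 equiv), MeCN, 0 °C → rt; then H2O
Reagents that add atoms: trimethylsilyl triflate, C[Si](C)(C)OS(=O)(=O)C(F)(F)F (silyl groups of 23, lost again with water)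
Why: The same acid-free cleavage of an aromatic MOM ether as in step 7 is used, the carboxyl being silylated in passing and the formyl group at most masked reversibly, and water should return both, so the benzylic C–O bond is never exposed to strong acid.

**Step 17**
Reactants: 24 3-[(1S)-1-(tert-butyldimethylsilyloxy)-3-methylbutyl]-6-(2-formyl-6-hydroxy-4-methylphenoxy)-2-methoxybenzoic acid
Product: 25 tenellic acid B
Conditions: HF·pyridine, THF/pyridine, 0 °C → rt
Reagents that add atoms: none
Why: Fluoride-driven desilylation breaks the Si–O bond only, so the C–O bond and the S configuration are retained, and aldehyde, phenol and acid tolerate the buffered reagent.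

**Compound list**
1 | 4-hydroxy-2-methoxybenzaldehyde | COc1cc(O)ccc1C=O | starting material
2 | 2-methoxy-4-(methoxymethoxy)benzaldehyde | COCOc1ccc(C=O)c(OC)c1 | intermediate
3 | isobutylmagnesium bromide | CC(C)C[Mg]Br | starting material
4 | rac-1-[2-methoxy-4-(methoxymethoxy)phenyl]-3-methylbutan-1-ol | COCOc1ccc(C(O)CC(C)C)c(OC)c1 | intermediate
5 | 1-[2-methoxy-4-(methoxymethoxy)phenyl]-3-methylbutan-1-one | COCOc1ccc(C(=O)CC(C)C)c(OC)c1 | intermediate
6 | (1S)-1-[2-methoxy-4-(methoxymethoxy)phenyl]-3-methylbutan-1-ol | COCOc1ccc([C@@H](O)CC(C)C)c(OC)c1 | intermediate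
7 | TBS ether of 6, S | COCOc1ccc([C@@H](O[Si](C)(C)C(C)(C)C)CC(C)C)c(OC)c1 | intermediate
8 | aryllithium from 7, lithium on the ring carbon between OMe and OMOM (not isolated) | COCOc1ccc([C@@H](O[Si](C)(C)C(C)(C)C)CC(C)C)c(OC)c1[Li] | intermediate
9 | benzyl 3-[(1S)-1-(TBS-oxy)-3-methylbutyl]-2-methoxy-6-(methoxymethoxy)benzoate | COCOc1ccc([C@@H](O[Si](C)(C)C(C)(C)C)CC(C)C)c(OC)c1C(=O)OCc1ccccc1 | intermediate
10 | benzyl 3-[(1S)-1-(TBS-oxy)-3-methylbutyl]-2-methoxy-6-(trimethylsilyloxy)benzoate (not isolated) | C[Si](C)(C)Oc1ccc([C@@H](O[Si](C)(C)C(C)(C)C)CC(C)C)c(OC)c1C(=O)OCc1ccccc1 | intermediate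
11 | benzyl 3-[(1S)-1-(TBS-oxy)-3-methylbutyl]-6-hydroxy-2-methoxybenzoate | Oc1ccc([C@@H](O[Si](C)(C)C(C)(C)C)CC(C)C)c(OC)c1C(=O)OCc1ccccc1 | intermediate
12 | triacetic acid lactone | Cc1cc(O)cc(=O)o1 | starting material
13 | 3-diazo-6-methyl-2H-pyran-2,4(3H)-dione | CC1=CC(=O)C(=[N+]=[N-])C(=O)O1 | intermediate
14 | benzyl ester of ring A with the 4-hydroxy-6-methyl-2-pyron-3-yl ether, S | COc1c([C@@H](O[Si](C)(C)C(C)(C)C)CC(C)C)ccc(Oc2c(O)cc(C)oc2=O)c1C(=O)OCc1ccccc1 | intermediate
15 | benzyl ester of ring A with the 4-(methoxymethoxy)-6-methyl-2-pyron-3-yl ether, S | COc1c([C@@H](O[Si](C)(C)C(C)(C)C)CC(C)C)ccc(Oc2c(OCOC)cc(C)oc2=O)c1C(=O)OCc1ccccc1 | intermediate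
16 | free benzoic acid from 15, S | COc1c([C@@H](O[Si](C)(C)C(C)(C)C)CC(C)C)ccc(Oc2c(OCOC)cc(C)oc2=O)c1C(=O)O | intermediate
17 | propargyl bromide | C#CCBr | starting material
18 | propargyl benzoate of ring A with the 4-(methoxymethoxy)-6-methyl-2-pyron-3-yl ether, S (key-step precursor) | COc1c([C@@H](O[Si](C)(C)C(C)(C)C)CC(C)C)ccc(Oc2c(OCOC)cc(C)oc2=O)c1C(=O)OCC#C | intermediate
19 | 2-oxabicyclo[2.2.2]octadienone cycloadduct, bridgeheads are former pyrone C3 and C6, bridgehead configuration undefined (not isolated) | COc1c([C@@H](O[Si](C)(C)C(C)(C)C)CC(C)C)ccc2c1C(=O)OCC1=CC3(C)C=C(OCOC)C1(O2)C(=O)O3 | intermediate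
20 | eight-membered dibenzo lactone (5H,7H-dibenzo[b,g][1,5]dioxocin-5-one) with OMe, OMOM, CH3 and the S TBS-oxy chain (key-step product) | COc1c([C@@H](O[Si](C)(C)C(C)(C)C)CC(C)C)ccc2c1C(=O)OCc1cc(C)cc(OCOC)c1O2 | intermediate
21 | hydroxy acid from lactone opening, S | COc1c([C@@H](O[Si](C)(C)C(C)(C)C)CC(C)C)ccc(Oc2c(OCOC)cc(C)cc2CO)c1C(=O)O | intermediate
22 | MOM- and TBS-protected tenellic acid B, S | COc1c([C@@H](O[Si](C)(C)C(C)(C)C)CC(C)C)ccc(Oc2c(OCOC)cc(C)cc2C=O)c1C(=O)O | intermediate
23 | trimethylsilyl ester and aryl trimethylsilyl ether from 22 (not isolated) | COc1c([C@@H](O[Si](C)(C)C(C)(C)C)CC(C)C)ccc(Oc2c(O[Si](C)(C)C)cc(C)cc2C=O)c1C(=O)O[Si](C)(C)C | intermediate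
24 | TBS-protected tenellic acid B, S | COc1c([C@@H](O[Si](C)(C)C(C)(C)C)CC(C)C)ccc(Oc2c(O)cc(C)cc2C=O)c1C(=O)O | intermediate
25 | tenellic acid B, S | COc1c([C@@H](O)CC(C)C)ccc(Oc2c(O)cc(C)cc2C=O)c1C(=O)O | target

Total step count: 17. Longest linear sequence: 16 steps (steps 1–7 and 9–17; step 8 is a one-step branch from 12).

**Steps most likely to fail**

Step 13. The cycloaddition may be too slow. The ester has to reach its less favoured rotamer, an eight-membered transition state costs entropy, and an electron-rich pyrone is a poor partner for an unactivated alkyne. Thermal loss of the acetal or unspecific decomposition may then overtake ring closure.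

The fallback gives up the pyrone and forms the ether by known nucleophilic aromatic substitution. It sets out from 11 and comes back at 22.
- Commercial 2-fluoro-5-methylphenol would be treated with MOMCl/iPr2NEt to give 1-fluoro-2-(methoxymethoxy)-4-methylbenzene F1.
- Lithiation next to fluorine (s-BuLi, TMEDA, THF, −78 °C) would give the 3-lithio derivative of that fluoroarene F2, and a DMF quench would give 2-fluoro-3-(methoxymethoxy)-5-methylbenzaldehyde F3.
- The phenoxide of 11 (K2CO3, DMF, 80–100 °C) would displace the formyl-activated fluoride to give the benzyl ester of the protected diaryl ether aldehyde F4.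
- Brief hydrogenolysis of the benzyl ester (H2, Pd/C, EtOAc, stopped after one equivalent) would give 22.

Step 9. The carbenoid may be diverted into attack on an aromatic C–H bond of the electron-rich ring A, Wolff rearrangement or dimerisation, because the phenol O–H is hydrogen-bonded to the neighbouring ester and is a weak nucleophile.

The fallback builds the pyrone on the oxygen by enolate chemistry. It sets out from 11 and comes back at 14.
- O-alkylation of 11 with ethyl 2-chloroacetoacetate (K2CO3, acetone, reflux) would give the ethyl 2-aryloxy-3-oxobutanoate F5, whose α-carbon is configurationally labile.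
- Double deprotonation with LDA (THF, −78 °C) would give the dilithio dianion F6, and γ-acylation with N-methoxy-N-methylacetamide would give the ethyl 2-aryloxy-3,5-dioxohexanoate F7.
- DBU in toluene at reflux would close the 4-hydroxy-2-pyrone with loss of ethanol to give 14.

Step 16. The free carboxyl and formyl groups may tie up the silyl triflate/bipyridyl pair so that acetal cleavage stalls, or long exposure may erode the silyl ether.

The fallback changes the order of events, so that the acetal is removed before acid and aldehyde exist. It sets out from 20 and comes back at 24.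
- Lactone 20 would be treated as in step 7 to give the aryl trimethylsilyl ether of the lactone F8, and water would then give the phenol lactone F9.
- LiOH in THF/H2O would open it to the phenolic hydroxy acid F10.
- Activated MnO2 (EtOAc, rt), which is known to oxidise hydroxybenzyl alcohols selectively at the benzylic carbon, would give 24.

**Further compounds**
F1 | step 13 | 1-fluoro-2-(methoxymethoxy)-4-methylbenzene | COCOc1cc(C)ccc1F
F2 | step 13 | 3-lithio derivative of F1, lithium next to fluorine (not isolated) | COCOc1cc(C)cc([Li])c1F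
F3 | step 13 | 2-fluoro-3-(methoxymethoxy)-5-methylbenzaldehyde | COCOc1cc(C)cc(C=O)c1F
F4 | step 13 | benzyl 3-[(1S)-1-(TBS-oxy)-3-methylbutyl]-6-[2-formyl-6-(methoxymethoxy)-4-methylphenoxy]-2-methoxybenzoate | COc1c([C@@H](O[Si](C)(C)C(C)(C)C)CC(C)C)ccc(Oc2c(OCOC)cc(C)cc2C=O)c1C(=O)OCc1ccccc1
F5 | step 9 | ethyl 2-aryloxy-3-oxobutanoate from 11 | CCOC(=O)C(Oc1ccc([C@@H](O[Si](C)(C)C(C)(C)C)CC(C)C)c(OC)c1C(=O)OCc1ccccc1)C(C)=O
F6 | step 9 | dilithio dianion of F5 (not isolated) | [Li+].[Li+].C=C([O-])C(Oc1ccc([C@@H](O[Si](C)(C)C(C)(C)C)CC(C)C)c(OC)c1C(=O)OCc1ccccc1)=C([O-])OCC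
F7 | step 9 | ethyl 2-aryloxy-3,5-dioxohexanoate from 11 | CCOC(=O)C(Oc1ccc([C@@H](O[Si](C)(C)C(C)(C)C)CC(C)C)c(OC)c1C(=O)OCc1ccccc1)C(=O)CC(C)=O
F8 | step 16 | aryl trimethylsilyl ether of the eight-membered lactone (not isolated) | COc1c([C@@H](O[Si](C)(C)C(C)(C)C)CC(C)C)ccc2c1C(=O)OCc1cc(C)cc(O[Si](C)(C)C)c1O2
F9 | step 16 | phenol lactone, TBS ether retained | COc1c([C@@H](O[Si](C)(C)C(C)(C)C)CC(C)C)ccc2c1C(=O)OCc1cc(C)cc(O)c1O2
F10 | step 16 | phenolic hydroxy acid, TBS ether retained | COc1c([C@@H](O[Si](C)(C)C(C)(C)C)CC(C)C)ccc(Oc2c(O)cc(C)cc2CO)c1C(=O)O
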